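**Retrosynthetic overview**
- Target ⇒ butanoylation of the C11 tertiary alcohol; C15 methyl by lactone‑enolate methylation then kinetic protonation; oxonene (ring D) by ring‑closing metathesis at C6=C7.
- Tetrahydrofuran (ring C) ⇒ C2–OH + C9 acetal → cyclic oxocarbenium ion + 2‑methylallylsilane (C8–C9), carried out only after ring B is seven‑membered.
- ε‑Lactone ⇒ ring expansion of the ring‑B cyclohexanone of a trans‑decalin: oxygen inserted between C16 and quaternary C3 (C→O 1,2‑shift, retention), delivered from a peroxycarbonate tethered on C2–OH.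
- Decalin ⇒ Claisen closure of ring B onto ring A; C3 by Michael addition/Wittig, C2 by enolate‑protected hydride reduction, C10 by formylation of a regiodefined silyl enol ether.
- Ring A ⇒ organocatalytic Michael/aldol of methyl vinyl ketone with methyl 4‑oxobutanoate (sets C14). Ring order: A, B, expanded B (lactone), C, D.

**Notation (one assumption).** C1–C16 are the target carbons in eunicellane numbering: C11 bears the butanoate and a methyl; C14 bears C15(H)(Me)–C16(=O)O; C1 and C10 are the ring‑fusion CH groups; C2 and C9 are the ether carbons; C3 is the lactone carbinol carbon; C6=C7(Me) is the alkene. Ring A = C1, C10–C14; ring B = C1–C2–C3–C16–C15–C14. Decalin locants 1, 2, 3, 4, 4a, 5, 6, 7, 8, 8a = C2, C3, C16, C15, C14, C13, C12, C11, C10, C1. The sulfur‑bearing carbon (C10) in 7, 8, 10, 11, 13, C3 in 8 and C9 in 21 are epimer mixtures and are left undefined in the SMILES on purpose. The route is designed on paper and has not been run; selectivities are predicted.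

**Step 1**
Reactants: 1 methyl vinyl ketone; 2 methyl 4-oxobutanoate
Product: 4 methyl 2-[(1S)-4-oxocyclohex-2-en-1-yl]acetate, via keto aldehyde 3 (not isolated)
Conditions: (S)-α,α-diphenylprolinol trimethylsilyl ether (10 mol%), 4-nitrophenol (20 mol%), CH2Cl2, 4 °C; then p-TsOH·H2O (10 mol%), toluene, 50 °C
Reagents that add atoms: none
Why: Enamine-catalysed Michael addition (the diarylsilyloxymethyl group shields one enamine face, giving the S centre that becomes C14) followed by intramolecular aldol condensation, i.e. an organocatalytic Robinson annulation.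

**Step 2**
Reactants: 4 methyl 2-[(1S)-4-oxocyclohex-2-en-1-yl]acetate
Product: 5 methyl 2-[(1S)-4-oxo-3-(phenylsulfanyl)cyclohex-2-en-1-yl]acetate
Conditions: PhSCl, CH2Cl2, −78 °C → rt; then Et3N, 0 °C
Reagents that add atoms: benzenesulfenyl chloride ClSc1ccccc1
Why: Electrophilic addition of the sulfenyl chloride across the enone and E1cB loss of HCl (α-sulfenylation by addition–elimination) puts a removable handle on C10 without touching C14.

**Step 3**
Reactants: 5 methyl 2-[(1S)-4-oxo-3-(phenylsulfanyl)cyclohex-2-en-1-yl]acetate; 6 propanal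
Product: 7 methyl 2-[(1S,2R)-4-oxo-3-(phenylsulfanyl)-2-propanoylcyclohexyl]acetate
Conditions: (n-Bu4N)4[W10O32] (2 mol%), MeCN, 390 nm LEDs, rt
Reagents that add atoms: none
Why: Decatungstate hydrogen-atom-transfer photocatalysis turns the aldehyde into a nucleophilic acyl radical that adds (Giese hydroacylation) to C1 anti to the C14 side chain, setting C1 trans to C14.

**Step 4**
Reactants: 7 methyl 2-[(1S,2R)-4-oxo-3-(phenylsulfanyl)-2-propanoylcyclohexyl]acetate
Product: 8 (4aS,8aR)-2-methyl-8-(phenylsulfanyl)decalin-1,3,7-trione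
Conditions: KOtBu (2.2 equiv), THF, 0 °C → rt; then 1 M HCl
Reagents that add atoms: none
Why: Intramolecular Claisen (Dieckmann-type) condensation of the ethyl-ketone enolate (C3) onto the ester closes ring B, driven by the acidic 2-methyl-1,3-dione, and the epimerisable C1 settles in the trans-decalin.

**Step 5**
Reactants: 8 (4aS,8aR)-2-methyl-8-(phenylsulfanyl)decalin-1,3,7-trione; 9 acrolein
Product: 10 3-[(2R,4aS,8aR)-2-methyl-1,3,7-trioxo-8-(phenylsulfanyl)decalin-2-yl]propanal
Conditions: Et3N (10 mol%), MeCN–H2O, rt
Reagents that add atoms: none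
Why: Michael addition of the 2-methyl-1,3-dione to acrolein; only the dione is acidic enough for amine catalysis, and stereoelectronically preferred axial attack on the trans-decalin enolate is expected to place the new chain axial and so set quaternary C3.

**Step 6**
Reactants: 10 3-[(2R,4aS,8aR)-2-methyl-1,3,7-trioxo-8-(phenylsulfanyl)decalin-2-yl]propanal
Product: 11 (2R,4aS,8aR)-2-(but-3-en-1-yl)-2-methyl-8-(phenylsulfanyl)decalin-1,3,7-trione
Conditions: Ph3PCH3Br, KN(SiMe3)2, THF, −78 → 0 °C
Reagents that add atoms: methylenetriphenylphosphorane C=P(c1ccccc1)(c1ccccc1)c1ccccc1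
Why: Wittig methylenation is selective for the aldehyde over the three hindered or enolisable ketones and completes the but-3-enyl arm needed for the later metathesis.

**Step 7**
Reactants: 11 (2R,4aS,8aR)-2-(but-3-en-1-yl)-2-methyl-8-(phenylsulfanyl)decalin-1,3,7-trione
Product: 13 (1S,2S,4aS,8aR)-2-(but-3-en-1-yl)-1-hydroxy-2-methyl-8-(phenylsulfanyl)decalin-3,7-dione, via dilithium bis-enolate 12 (not isolated)
Conditions: LiN(iPr)2 (2.2 equiv), THF, −78 °C; then LiAlH4, −78 → −40 °C; aq. KNaC4H4O6
Reagents that add atoms: none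
Why: In situ enolate protection: kinetic deprotonation masks the C11 and C16 ketones, so hydride reduces only the C2 ketone (no accessible α-hydrogen), by axial attack anti to the axial butenyl group, giving the equatorial C2–OH.

**Step 8**
Reactants: 13 (1S,2S,4aS,8aR)-2-(but-3-en-1-yl)-1-hydroxy-2-methyl-8-(phenylsulfanyl)decalin-3,7-dione
Product: 14 C10=C11 trimethylsilyl enol ether carrying the C2 trimethylsilyl ether
Conditions: SmI2 (2.5 equiv), THF, −78 °C; then Me3SiCl, Et3N, −78 °C → rt
Reagents that add atoms: chlorotrimethylsilane C[Si](C)(C)Cl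
Why: Two single-electron transfers from divalent samarium cleave the α-phenylthio ketone much faster than they touch the isolated ketone, giving the regiodefined C10–C11 enolate, which is trapped on oxygen (reductive desulfurisation/silylation).

**Step 9**
Reactants: 14 C10=C11 trimethylsilyl enol ether carrying the C2 trimethylsilyl ether
Product: 15 hydroxy diketone with axial C10 dimethoxymethyl group
Conditions: HC(OMe)3, Me3SiOTf (10 mol%), CH2Cl2, −78 °C; then PPTS (cat.), MeOH, 0 °C
Reagents that add atoms: trimethyl orthoformate COC(OC)OC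
Why: Mukaiyama-type addition of the enol ether to the dimethoxycarbenium ion; axial attack anti to H1 is reinforced because the equatorial path and the equatorial product clash with the peri C2 oxygen, so C9 enters axial and cis to C2 (sets C10), and mild acid methanolysis frees C2–OH.

**Step 10**
Reactants: 15 hydroxy diketone with axial C10 dimethoxymethyl group
Product: 18 ring-expanded ε-lactone keto alcohol, via imidazole carbamate 16 (not isolated), via peroxycarbonic acid monoester 17 (not isolated)
Conditions: 1,1'-carbonyldiimidazole, DBU (10 mol%), CH2Cl2, rt; then urea·H2O2, 0 °C → rt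
Reagents that add atoms: hydrogen peroxide OO
Why: Proposed new method: C2–OH is turned by carbonyldiimidazole and then H2O2 into a peroxycarbonic acid monoester whose OOH can reach only the β-placed C16 carbonyl (seven-membered cyclic Criegee adduct) and not the remote C11 ketone or the alkene; antiperiplanar 1,2-shift of quaternary C3 from carbon to oxygen with retention expels the monoalkyl carbonate (which loses CO2 to return C2–OH), expands ring B to the ε-lactone and creates the C3–O stereocentre; closest known chemistry is the intermolecular Baeyer–Villiger oxidation with peroxy acids or percarbonates and hydroxyl-directed or tethered intramolecular oxygen transfer.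

**Step 11**
Reactants: 18 ring-expanded ε-lactone keto alcohol
Product: 19 lactone diol with C11 tertiary alcohol
Conditions: MeMgBr, CeCl3, THF, −78 °C
Reagents that add atoms: methylmagnesium bromide C[Mg]Br
Why: Organocerium 1,2-addition is selective for the ketone over the lactone, and attack anti to the axial acetal on C10 puts the methyl axial and the C11 oxygen cis to C9.

**Step 12**
Reactants: 19 lactone diol with C11 tertiary alcohol; 20 trimethyl(2-methylallyl)silane
Product: 22 tetrahydrofuran diene, via cyclic methyl acetal 21 (not isolated)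
Conditions: CSA (cat.), 4 Å MS, CH2Cl2, rt; then 20, Me3SiOTf (20 mol%), MeCN–CH2Cl2, −78 → −40 °C
Reagents that add atoms: none
Why: Transacetalisation closes the tetrahydrofuran (it cannot form while ring B is a six-membered chair, hence the ring expansion comes first) and Hosomi–Sakurai allylation of the cyclic oxocarbenium ion anti to the C10–C11 bond sets C9 with the 2-methylallyl group cis to C3.

**Step 13**
Reactants: 22 tetrahydrofuran diene
Product: 23 tetracyclic (Z)-oxonene lactone
Conditions: second-generation Hoveyda–Grubbs catalyst [RuCl2(H2IMes)(=CH–C6H4-2-OiPr)] (10 mol%), toluene (2 mM), 80 °C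
Reagents that add atoms: none
Why: Ring-closing metathesis of the mono- and 1,1-disubstituted alkenes forms C6=C7, and the nine-membered ring allows only the Z trisubstituted alkene.

**Step 14**
Reactants: 23 tetracyclic (Z)-oxonene lactone
Product: 25 debutanoyl target (C11 alcohol with natural C15 methyl), via 15-epi methyl lactone 24 (not isolated)
Conditions: LiN(iPr)2 (2.2 equiv), THF, −78 °C, MeI; then LiN(iPr)2 (2.5 equiv), −78 °C; then 2,6-di-tert-butyl-4-methylphenol, −78 °C
Reagents that add atoms: iodomethane CI
Why: Lactone-enolate methylation followed by re-enolisation and kinetic protonation with a bulky acid from the face opposite the oxonene bridge places hydrogen anti and methyl syn to C4, the natural but less stable C15 configuration, whichever way the methylation itself went.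

**Step 15**
Reactants: 25 debutanoyl target (C11 alcohol with natural C15 methyl); 26 butanoyl chloride
Product: 27 target CNP0294597.2
Conditions: pyridine, DMAP (20 mol%), CH2Cl2, 40 °C
Reagents that add atoms: none
Why: DMAP-catalysed acylation (acylpyridinium transfer) of the only free hydroxyl, the C11 tertiary alcohol, under conditions too weakly basic to epimerise C15.

**Compound list**
1 | but-3-en-2-one (methyl vinyl ketone) | CC(=O)C=C | starting material
2 | methyl 4-oxobutanoate | COC(=O)CCC=O | starting material
3 | methyl (3S)-3-formyl-6-oxoheptanoate | COC(=O)C[C@@H](C=O)CCC(C)=O | intermediate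
4 | methyl 2-[(1S)-4-oxocyclohex-2-en-1-yl]acetate (ring A; stereocentre is C14) | COC(=O)C[C@H]1C=CC(=O)CC1 | intermediate
5 | methyl 2-[(1S)-4-oxo-3-(phenylsulfanyl)cyclohex-2-en-1-yl]acetate | COC(=O)C[C@H]1C=C(Sc2ccccc2)C(=O)CC1 | intermediate
6 | propanal | CCC=O | starting material
7 | methyl 2-[(1S,2R)-4-oxo-3-(phenylsulfanyl)-2-propanoylcyclohexyl]acetate (C1/C14 trans; both C10 epimers) | COC(=O)C[C@@H]1CCC(=O)C(Sc2ccccc2)[C@H]1C(=O)CC | intermediate
8 | (4aS,8aR)-2-methyl-8-(phenylsulfanyl)decalin-1,3,7-trione (trans-fused; dione enolised; C3 and C10 epimers) | CC1C(=O)C[C@@H]2CCC(=O)C(Sc3ccccc3)[C@H]2C1=O | intermediate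
9 | prop-2-enal (acrolein) | C=CC=O | starting material
10 | 3-[(2R,4aS,8aR)-2-methyl-1,3,7-trioxo-8-(phenylsulfanyl)decalin-2-yl]propanal (quaternary C3; chain axial) | O=CCC[C@]1(C)C(=O)C[C@@H]2CCC(=O)C(Sc3ccccc3)[C@H]2C1=O | intermediate
11 | (2R,4aS,8aR)-2-(but-3-en-1-yl)-2-methyl-8-(phenylsulfanyl)decalin-1,3,7-trione | C=CCC[C@]1(C)C(=O)C[C@@H]2CCC(=O)C(Sc3ccccc3)[C@H]2C1=O | intermediate
12 | dilithium bis-enolate of 11 (C16–C15 and C11–C10 enolates; C2 ketone free) | C=CCC[C@]1(C)C([O-])=C[C@@H]2CCC([O-])=C(Sc3ccccc3)[C@H]2C1=O.[Li+].[Li+] | intermediate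
13 | (1S,2S,4aS,8aR)-2-(but-3-en-1-yl)-1-hydroxy-2-methyl-8-(phenylsulfanyl)decalin-3,7-dione (equatorial C2–OH) | C=CCC[C@]1(C)C(=O)C[C@@H]2CCC(=O)C(Sc3ccccc3)[C@H]2[C@@H]1O | intermediate
14 | desulfurised 13 as its C10=C11 trimethylsilyl enol ether and C2 trimethylsilyl ether (C1, C2, C3, C14 unchanged) | C=CCC[C@]1(C)C(=O)C[C@@H]2CCC(O[Si](C)(C)C)=C[C@H]2[C@@H]1O[Si](C)(C)C | intermediate
15 | trans-decalin with C16 and C11 ketones, equatorial C2–OH, and axial dimethoxymethyl (C9) on C10 cis to C2; C1, C3, C14 as before | C=CCC[C@]1(C)C(=O)C[C@@H]2CCC(=O)[C@@H](C(OC)OC)[C@H]2[C@@H]1O | intermediate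
16 | C2 O-(imidazol-1-ylcarbonyl) derivative of 15 | C=CCC[C@]1(C)C(=O)C[C@@H]2CCC(=O)[C@@H](C(OC)OC)[C@H]2[C@@H]1OC(=O)n1ccnc1 | intermediate
17 | C2 O-(hydroperoxycarbonyl) derivative of 15 (peroxycarbonic acid monoester) | C=CCC[C@]1(C)C(=O)C[C@@H]2CCC(=O)[C@@H](C(OC)OC)[C@H]2[C@@H]1OC(=O)OO | intermediate
18 | ε-lactone from 15 (O inserted between C16 and C3 with retention; C11 ketone, C2–OH and C10 acetal kept) | C=CCC[C@]1(C)OC(=O)C[C@@H]2CCC(=O)[C@@H](C(OC)OC)[C@H]2[C@@H]1O | intermediate
19 | 18 with C11 converted to the tertiary alcohol (methyl axial; OH cis to C9) | C=CCC[C@]1(C)OC(=O)C[C@@H]2CC[C@@](C)(O)[C@@H](C(OC)OC)[C@H]2[C@@H]1O | intermediate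
20 | trimethyl(2-methylallyl)silane | C=C(C)C[Si](C)(C)C | starting material
21 | cyclic methyl acetal: tetrahydrofuran closed between the C2 oxygen and C9 (C9 anomers) | O[C@]1(C)CC[C@@H]2[C@H]3[C@@H]1C(OC)O[C@@H]3[C@](C)(CCC=C)OC(=O)C2 | intermediate
22 | tricyclic lactone with C9 2-methylallyl (cis to C3 across the ring oxygen) and C3 but-3-enyl; all other centres as in the target | O[C@]1(C)CC[C@@H]2[C@H]3[C@@H]1[C@H](CC(C)=C)O[C@@H]3[C@](C)(CCC=C)OC(=O)C2 | intermediate
23 | tetracyclic lactone with (Z)-C6=C7 oxonene, C15 unsubstituted, C11 tertiary alcohol | O[C@]1(C)CC[C@@H]2[C@H]3[C@@H]1[C@@H]1C/C(C)=C\CC[C@](C)(OC(=O)C2)[C@H]3O1 | intermediate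
24 | C15-methyl lactone, 15-epimer of 25 | O[C@]1(C)CC[C@@H]2[C@H]3[C@@H]1[C@@H]1C/C(C)=C\CC[C@](C)(OC(=O)[C@H]2C)[C@H]3O1 | intermediate
25 | debutanoyl target: C11 tertiary alcohol with natural C15 methyl | O[C@]1(C)CC[C@@H]2[C@H]3[C@@H]1[C@@H]1C/C(C)=C\CC[C@](C)(OC(=O)[C@@H]2C)[C@H]3O1 | intermediate
26 | butanoyl chloride | CCCC(Cl)=O | starting material
27 | CNP0294597.2 (C11 butanoate of 25) | CCCC(=O)O[C@]1(C)CC[C@@H]2[C@H]3[C@@H]1[C@@H]1C/C(C)=C\CC[C@](C)(OC(=O)[C@@H]2C)[C@H]3O1 | target

**Totals.** 15 steps; longest linear sequence 15 steps.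

**Steps most likely to fail, with fallbacks**

Step 5 (facial selectivity at quaternary C3). If the Michael addition does not favour the axial face, the order in which the two C3 substituents arrive is reversed. Starting from 5, decatungstate hydroacylation with hept-6-enal in place of propanal gives methyl 2-[(1S,2R)-2-(hept-6-enoyl)-4-oxo-3-(phenylsulfanyl)cyclohexyl]acetate F1. Claisen cyclisation with KOtBu gives (4aS,8aR)-2-(but-3-en-1-yl)-8-(phenylsulfanyl)decalin-1,3,7-trione F2. C-methylation (MeI, K2CO3, acetone) then brings the methyl in last, so the face preferred by the incoming electrophile now leaves the butenyl group axial. This returns to the route at 11 and replaces steps 3 to 6.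

Step 10 (the new tethered Baeyer–Villiger ring expansion). Known chemistry replaces it by reversing the order of methyl addition and oxidation. From 15, MeTi(OiPr)3 (THF, −30 °C), which discriminates ketones sterically, adds only to the ring-A ketone and gives the C11-methyl carbinol keto acetal F3. The one remaining ketone is then ring-expanded with m-chloroperbenzoic acid/NaHCO3 (CH2Cl2, 0 °C), or, to spare the terminal alkene, with bis(trimethylsilyl) peroxide and SnCl4/trans-cyclohexane-1,2-diamine. This returns to the route at 19.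

Step 14 (contra-thermodynamic protonation at C15). From 23, the lactone enolate (LiN(iPr)2) is trapped with Eschenmoser's salt [Me2N=CH2]I to give the 15-(dimethylaminomethyl) lactone F4. Quaternisation (MeI) and elimination (DBU) give the 15-methylene lactone F5. Hydrogenation (H2, RhCl(PPh3)3, benzene) reduces only the 1,1-disubstituted alkene and delivers hydrogen to its exposed face, returning to the route at 25.

**Further compounds**
F1 | step 5 | methyl 2-[(1S,2R)-2-(hept-6-enoyl)-4-oxo-3-(phenylsulfanyl)cyclohexyl]acetate | COC(=O)C[C@@H]1CCC(=O)C(Sc2ccccc2)[C@H]1C(=O)CCCCC=C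
F2 | step 5 | (4aS,8aR)-2-(but-3-en-1-yl)-8-(phenylsulfanyl)decalin-1,3,7-trione | C=CCCC1C(=O)C[C@@H]2CCC(=O)C(Sc3ccccc3)[C@H]2C1=O
F3 | step 10 | 15 with C11 converted to the tertiary methyl carbinol (C16 ketone kept) | C=CCC[C@]1(C)C(=O)C[C@@H]2CC[C@@](C)(O)[C@@H](C(OC)OC)[C@H]2[C@@H]1O
F4 | step 14 | 15-(dimethylaminomethyl) derivative of 23 | O[C@]1(C)CC[C@@H]2[C@H]3[C@@H]1[C@@H]1C/C(C)=C\CC[C@](C)(OC(=O)C2CN(C)C)[C@H]3O1
F5 | step 14 | 15-methylene derivative of 23 | O[C@]1(C)CC[C@@H]2[C@H]3[C@@H]1[C@@H]1C/C(C)=C\CC[C@](C)(OC(=O)C2=C)[C@H]3O1
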